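I began with a subtraction on the last two readings of Thursday's run. In these flasks solid monomer dissolves into free monomer, and free monomer goes into chains at the initiator and at the living ends.

| setting | Wednesday's | Thursday's | oak | birch | maple | ash |
|---|---|---|---|---|---|---|
| solid monomer | 0.050 M | 0.050 M | 0.050 M | 0.050 M | 0.050 M | 0.050 M |
| initiator | 2.5 mM | 3.8 mM | 5.0 mM | 5.0 mM | 5.0 mM | 5.0 mM |
| temperature | 0 °C | 33 °C | 5 °C | 25 °C | −15 °C | 45 °C |
| remark | run made earlier | run made earlier |  |  |  |  |
| time |  |  | 3.0 d | 3.0 d | 3.0 d | 3.0 d |

| Wednesday's: time / d | Wednesday's: monomer in chains / % | Thursday's: time / h | Thursday's: monomer in chains / % |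
|---|---|---|---|
| 0.250 | 0 | 1.50 | 0.5 |
| 0.625 | 0.2 | 4.00 | 0 |
| 1.67 | 0.3 | 10.0 | 1.4 |
| 4.00 | 2.9 | 25.0 | 4.5 |

(scatter of a reading: 0.3 percentage points)

- solid, in amounts per volume of the solution: solid monomer
- the analysis behind the earlier runs scatters by 0.3 percentage points, standard deviation
- reactions considered so far: free monomer + initiator -> living end + monomer in chains; solid monomer <-> free monomer; monomer in chains + initiator <-> isomer of the product + initiator; free monomer + living end -> monomer in chains + living end
- at the start none of the solid monomer is in solution

* the flask that comes out highest in amount of monomer in chains, in percent of the solid monomer charged, or "all alike" when all lie within 1.5 percentage points (oak / birch / maple / ash / all alike)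
* monomer in chains at the end, in percent of the solid monomer charged, oak
* monomer in chains at the end, in percent of the solid monomer charged, birch
* monomer in chains at the end, in percent of the solid monomer charged, maple
* monomer in chains at the end, in percent of the solid monomer charged, ash

Ash looked nearly the same as Thursday's run: 0.050 M of solid monomer in both, 45 °C against 33 °C, 5.0 mM of initiator against 3.8 mM. From 10.0 h to 25.0 h, Thursday's time grew 2.50-fold and its chains 3.21-fold, less than the 6.25-fold of a square law. So I drew a straight line there. Thursday's feed is 0.103 mM h⁻¹, the monomer entering chains per hour if the curve runs straight. With a scatter of 0.3 percentage points on each reading, it is a reading. Wednesday's last slope was lower, 0.0232 mM h⁻¹.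

I took dissolving as the rate-limiting step in Thursday's run, in birch and in ash. Thursday's last reading was 4.5% after 25.0 h, but ash runs to 72 h, so the same line gives ash 14.9%. A line from the start errs by Thursday's lag, 3.23 h, which is small beside 72 h. At the feed the charge lasts 20.2 d, longer than 3.0 d. I committed to about 14.9% for ash and for birch, with oak and maple below it.

The forecast gave 0.8% for maple, 5% for oak, 25% for birch and 75% for ash, higher than my line for ash, and it said: “This makes ash very uncertain, though it is probably still highest.”

Ash gave 19.0%, more than birch at 14.3%, oak at 4.83% and maple at 0.704%.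

    free monomer + initiator → living end + monomer in chains (k = 15.0 L mol⁻¹ h⁻¹, Ea = 54.0 kJ mol⁻¹)
    solid monomer ⇌ free monomer, rate k2*(cs2 - [free monomer]) while solid is left; crystals form when [free monomer] > cs2 (solubility = 2.90 mM, k = 0.0540 h⁻¹)
    monomer in chains + initiator ⇌ isomer of the product + initiator, rate k3*[initiator]*[monomer in chains] forward; the back reaction follows from the equilibrium constant (K = 0.120, k = 66.0 L mol⁻¹ h⁻¹, Ea = 46.0 kJ mol⁻¹, ΔH = −10.0 kJ mol⁻¹)
    free monomer + living end → monomer in chains + living end, rate k4*[living end]*[free monomer] (k = 73.0 L mol⁻¹ h⁻¹, Ea = 63.0 kJ mol⁻¹)
    (constants at 25 °C)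

At 3.00 d, ash made free monomer and used it up at a ratio of 0.996. The feed had given 14.9%, which is 4.1 points under ash, whose mean pace into chains was 0.132 mM h⁻¹. Ash read early, at 20 h, is the second test. The feed gives 4.12% there, and that flask held 4.82%, with 95% of the solid monomer still there, solid or dissolved.

Readings and results were generated by integration for substances that don't exist.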